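| setting | epsilon | gamma | theta | beta | oak | ash | alder | cedar | birch |
|---|---|---|---|---|---|---|---|---|---|
| substrate | 0.28 M | 0.28 M | 0.28 M | 0.56 M | 0.28 M | 0.28 M | 0.28 M (in portions, 5, over 30 min) | 0.28 M (fed, over 3.0 min) | 0.28 M (fed, over 30 min) |
| reagent | 0.266 M | 0.13 M | 0.53 M | 0.266 M | 0.266 M | 0.266 M (fed, over 30 min) | 0.266 M | 0.266 M | 0.266 M |
| temperature | 65 °C | 80 °C | 65 °C | 80 °C | 80 °C |  | 80 °C | 80 °C | 80 °C |
| remark | run made earlier | run made earlier | run made earlier | run made earlier | everything together at the start | the addition at 50 °C, then warmed to 80 °C; the feed brings no volume worth counting | first portion at the start, last at 30 min | all else is in the flask from the start; the feed brings no volume worth counting | all else is in the flask from the start; the feed brings no volume worth counting |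
| time |  |  |  |  | 50 min | 50 min | 50 min | 50 min | 50 min |

| run | time / min | target / % |
|---|---|---|
| epsilon | 5.00 | 60.2 |
| epsilon | 15.0 | 81.9 |
| epsilon | 30.0 | 84.9 |
| epsilon | 40.0 | 83.1 |
| epsilon | 60.0 | 77.9 |
| epsilon | 80.0 | 74.3 |
| epsilon | 120 | 64.8 |
| gamma | 5.00 | 41.5 |
| gamma | 8.00 | 40.4 |
| gamma | 12.0 | 35.1 |
| gamma | 15.0 | 34.9 |
| gamma | 25.0 | 29.8 |
| gamma | 40.0 | 23.5 |
| gamma | 60.0 | 14.8 |
| theta | 10.0 | 96.0 |
| theta | 15.0 | 96.7 |
| theta | 25.0 | 95.0 |
| theta | 30.0 | 90.4 |
| theta | 50.0 | 85.8 |
| theta | 80.0 | 76.0 |
| theta | 120 | 66.3 |
| beta | 5.00 | 43.5 |
| beta | 10.0 | 39.0 |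
| beta | 15.0 | 35.5 |
| beta | 30.0 | 26.3 |
| beta | 60.0 | 15.4 |

(standard deviation of a reading: 1 percentage point)

- the earlier runs were read with a standard deviation of 1 percentage point

* the flask with the highest amount of target, in percent of the substrate charged ("all alike" if they lie within 1.5 percentage points) (oak / ash / alder / cedar / birch / all alike)
* final target, as a percentage of the substrate charged, in oak
* final target, as a percentage of the substrate charged, in ash
* final target, as a percentage of the substrate charged, in alder
* final target, as a percentage of the substrate charged, in cedar
* final target, as a percentage of the substrate charged, in birch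

At 80 °C the target peak shrinks with time once it is made, so I reckon with that loss. In gamma it falls from 41.5% at 5.00 min to 14.8% at 60.0 min, which gives the hot loss constant k_L, the first-order rate at which formed target disappears at this temperature: 0.0187 /min. Beta, with another charge, reads 0.0189 /min. Epsilon at 65 °C reads 0.00311 /min, less than that, so I count hot minutes.

With c(reagent) 0.266 M under c(substrate) 0.28 M, reagent is the limiting reagent, and one reagent per target caps the yield at 95.0%. Gamma carried back to the start reads 45.6% against its own cap of 46.4%.

I reckon oak in two ways. The first multiplies the cap by the survival over 50 min and gives 37.2%. The second uses beta, which holds the same c(reagent): I interpolate its readings to 50 min and take twice the percentage, which gives 36.8%. They differ by 0.40 points, and a reading scatters by 1 point.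

The first way cheats, though, by dating the target's birth to the start, whereas the second reads beta by the clock, with beta's formation time already in its readings. The second way's doubling carries twice the scatter of a reading. Epsilon, colder, holds 63.4% of its cap at 5.00 min, so for the first way I guess a birth delay of 2.50 min, half that time. This correction adds 1.8 points and puts oak at 39.0%, which stands 2.2 points above the second way, and I keep this figure.

Feeding moves the mean birth later by half the feed time. Cedar comes to 40.1%, and birch and alder to 51.7%. Ash, if warmed promptly, has 20.0 min hot, which gives 65.3%, more than my figure for any other flask, so I commit to ash.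

The forecast also names ash, with 39.5% for oak, 64% for ash, 50.5% for alder, 40% for cedar and 51% for birch, on the ground that “time spent hot matters”, and its ash lies 1.3 points below mine.

The flasks give ash as the highest: oak 39.0%, ash 66.0%, alder 50.6%, cedar 39.7%, birch 50.0%.

    target ⇌ isomer of the product (K = 19.0, k = 3.20 × 10⁻⁴ /s, Ea = 114 kJ/mol, ΔH = −22.0 kJ/mol)
    substrate + reagent → target, rate k2*[substrate]^0.5*[reagent] (k = 0.0270 /M^0.5/s, Ea = 76.0 kJ/mol)
    (constants at 80 °C)

The target goes to isomer of the product, and oak holds 56.0% of it beside 39.0% target at 50.0 min. Left longer, oak's target stands lower, at 4.75% at 500 min. A neighbour of oak is charged with 1.1 M of substrate and the same reagent. Its cap is 24.2%, and k_L of 0.0187 /min with the same delay gives 9.95%. That neighbour gives 9.68% target, with 75.8% of its substrate still there.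

The runs are calculated for an exercise; the scatter is artificial.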